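| setting | Sunday's | Monday's | Friday's | delta | gamma |
|---|---|---|---|---|---|
| free monomer | 0.29 M | 0.65 M | 0.43 M | 0.43 M | 0.43 M |
| initiator | 11 mM | 11 mM | 5.5 mM | 11 mM | 11 mM |
| temperature | 55 °C | 75 °C | 55 °C | 60 °C | 90 °C |
| remark | run made earlier | run made earlier | run made earlier |  |  |
| time |  |  |  | 8.0 min | 8.0 min |

| run | time / min | monomer in chains / % |
|---|---|---|
| Sunday's | 0.417 | 2.9 |
| Sunday's | 0.667 | 6.3 |
| Sunday's | 0.833 | 11.7 |
| Sunday's | 1.33 | 19.1 |
| Sunday's | 2.00 | 27.2 |
| Sunday's | 3.00 | 41.2 |
| Sunday's | 5.00 | 57.6 |
| Monday's | 0.333 | 14.9 |
| Monday's | 0.667 | 29.9 |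
| Monday's | 1.00 | 40.0 |
| Monday's | 1.33 | 43.9 |
| Monday's | 2.00 | 53.3 |
| Monday's | 2.50 | 56.8 |
| Friday's | 1.00 | 7.0 |
| Friday's | 2.00 | 17.2 |
| Friday's | 3.00 | 25.0 |
| Friday's | 4.00 | 31.4 |
| Friday's | 5.00 | 37.7 |

(each reading ± 1 percentage point)



- the best flask by amount of monomer in chains, in percent of the free monomer charged; "all alike" if 1.5 percentage points covers them all (delta / gamma / all alike)
- amount of monomer in chains at the end, in percent of the free monomer charged, delta
- amount of monomer in chains at the end, in percent of the free monomer charged, gamma

The easy step comes first: I take the last reading of each run at 55 °C and turn it into a pseudo-first-order constant, the logarithm of the charge over what is not in chains, divided by the time. Sunday's run gives 0.172 /min and Friday's gives 0.0946 /min. These runs differ in free monomer, but if uptake is first order in it, that difference drops out. So I hold the constants against the initiator charges, 11 mM and 5.5 mM, and get 0.859. This reading, the power of [initiator] that carries one constant into the other, is the initiator order. It stands higher than 0.5, so I expect uptake to follow the initiator charge nearly one for one.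

But Monday's run slows. It gains 40.0% by 1.00 min, then less, 13 percentage points, by 2.00 min. I read this as a possible rival taking free monomer in the heat. If that rival ignores the initiator, then at one temperature and time the odds of chains against rival grow as the initiator charge to the power of the order. So watch what else the free monomer becomes. I put no number on delta myself.

The forecast reads this slowing otherwise, “the initiator is burning out”. It names delta as best, with 76% (68% to 84%) for delta and 42% (30% to 56%) for gamma.

Delta gives 73.1% and gamma 39.7%.

    free monomer + initiator → living end + monomer in chains (k = 0.130 /M/s, Ea = 48.0 kJ/mol)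
    free monomer + living end → monomer in chains + living end, rate k2*[living end]*[free monomer] (k = 0.460 /M/s, Ea = 53.0 kJ/mol)
    free monomer → uncatalysed product (k = 0.00140 /s, Ea = 104 kJ/mol)
    (constants at 60 °C)

Delta ends with 73.1% in chains and 22.0% as uncatalysed product, odds of 3.32, with [living end] at 0.0110 M. The neighbouring flask is delta charged with 0.044 M of initiator, 4.00 times delta's charge. The initiator order carries delta's odds to 10.9. That neighbour ends with 91.9% in chains and 8.08% as uncatalysed product, odds of 11.4.

The earlier runs and the new flask are simulated from invented constants; noise was put on by code.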